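The earlier runs and the new flask were computed with constants of no real substance; noise was put on by code.

The charge ratio of partner to substrate is 0.900, so partner taken one for one would leave 10.0% of the substrate over. Yet the north-west run reads 0% substrate at 50.0 min, less than that remainder. Two chemists read this differently, from these flasks and runs:

| flask | substrate | partner | protic impurity | remark | time |
|---|---|---|---|---|---|
| north-west | 16 mM | 14.4 mM | 0.32 mM | run made earlier |  |
| north-east | 16 mM | 14.4 mM | 0.48 mM | run made earlier |  |
| autumn | 16 mM (fed, over 1.0 h) | 14.4 mM | 0.320 mM | all else is in the flask from the start; the feed brings no volume worth counting | 80 min |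
| noon | 16 mM | 14.4 mM | 0.320 mM | everything together at the start | 80 min |
| summer | 16 mM | 14.4 mM (fed, over 1.0 h) | 0.320 mM | all else is in the flask from the start; the feed brings no volume worth counting | 80 min |
| midnight | 16 mM (in portions, 2, over 1.0 h) | 14.4 mM | 0.320 mM | first portion at the start, last at 1.0 h | 80 min |
| dawn | 16 mM | 14.4 mM (fed, over 15 min) | 0.320 mM | all else is in the flask from the start; the feed brings no volume worth counting | 80 min |

| run | time / min | target / % | substrate / % |
|---|---|---|---|
| north-west | 4.00 | 1 | 53 |
| north-west | 6.00 | 9 | 45 |
| north-west | 8.00 | 2 | 34 |
| north-west | 15.0 | 16 | 20 |
| north-west | 20.0 | 18 | 11 |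
| north-west | 30.0 | 24 | 5 |
| north-west | 50.0 | 42 | 0 |
| north-east | 0.833 | 2 | 88 |
| north-east | 2.50 | 1 | 67 |
| north-east | 5.00 | 1 | 52 |
| north-east | 6.00 | 1 | 47 |
| north-east | 10.0 | 10 | 32 |
| north-east | 12.0 | 7 | 24 |
| north-east | 15.0 | 13 | 14 |

(readings scatter by 2 percentage points)



* the flask that comes out highest in amount of target, in percent of the substrate charged, or "all alike" when all lie within 1.5 percentage points (autumn / noon / summer / midnight / dawn / all alike)
* target at the end, in percent of the substrate charged, autumn
* target at the end, in percent of the substrate charged, noon
* target at the end, in percent of the substrate charged, summer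
* target at the end, in percent of the substrate charged, midnight
* target at the end, in percent of the substrate charged, dawn

The first chemist says that substrate leaves by itself, at a constant rate, into an intermediate that meets partner later. The two runs differ in impurity, 0.32 mM against 0.48 mM, but at 6.00 min their substrate reads 45% and 47%. In the north-west run target climbs from 24% to 42% between 30.0 min and 50.0 min, while substrate falls from 5% to 0%. On this view a partner feed delays the last step.

The second chemist, whose reckoning I take as mine, looks at the slope. Over the first 2.50 min of the north-east run substrate falls at 0.160 /min. Between 15.0 min and 30.0 min of the north-west run it falls at 0.0924 /min, which is slower, though both are readings with their scatter. This suggests two paths: one that needs partner, pseudo-first-order at any moment with its rate following the partner then present, and one that does not. The late rate gives substrate a life of 10.8 min.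

Summer's partner feed of 1.0 h against that life gives 5.55. This ratio, the partner feed time over substrate's late life, is the feed number. Summer's number stands above one, so substrate's life covers 18.0% of the feed. Within one life, summer delivers partner worth 16.2% of the substrate charged, and I reckon its target near that. Dawn's feed number is 1.39, smaller, so I place dawn between summer and noon.

The forecast stands with the first view: noon highest at 53%, dawn 51%, summer 42%, “limited by low partner”, autumn 38% and midnight 36%.

The simulation gives noon highest at 48.2%, then autumn 38.4%, midnight 34.6%, dawn 34.2% and summer 16.2%. Partner belongs to the first step, as the second view held: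

    substrate + partner → intermediate (k = 0.110 /M/s)
    substrate → side product (k = 9.20 × 10⁻⁴ /s)
    intermediate → target (k = 5.90 × 10⁻⁴ /s)
    partner + protic impurity → quenched reagent (k = 13.0 /M/s)

At 80 min noon is not at rest: it holds 4.31% intermediate, and by 800 min its target has risen from 48.2% to 52.5%. By 800 min autumn and midnight reach 52.5% and 52.5%, level with noon, from 38.4% and 34.6% at 80 min: with partner in from the start, holding substrate back cost time, and that ground stays with the first view. Summer, fed over 18.0 min instead, has feed number 1.67 and gives 32.1%. As charged, summer's side product stands at 80.9% at 80 min and 80.9% at 800 min, while over the same span its target goes from 16.2% to 19.1%.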